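Raising the reagent from 0.030 M to 0.0600 M and running 15 h is a decision that hangs on one question: does more reagent speed the target or hold it back?

| flask | substrate | reagent | remark | time |
|---|---|---|---|---|
| autumn | 0.050 M | 0.030 M | run made earlier |  |
| flask | 0.050 M | 0.0600 M |  | 15 h |

autumn run (percent of the substrate charged)

| time / min | target / % | over-reaction product / % | substrate / % |
|---|---|---|---|
| 12.0 | 5.7 | 0.3 | 73.5 |
| 25.0 | 8.8 | 0 | 61.4 |
| 40.0 | 13.9 | 0 | 53.7 |
| 50.0 | 17.5 | 0.3 | 48.9 |
| 60.0 | 20.0 | 0 | 47.2 |
| 80.0 | 24.0 | 0.1 | 42.9 |
| 90.0 | 27.0 | 0.3 | 40.5 |

(scatter of a reading: 0.5 percentage points)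

- what was read earlier has a scatter of 0.5 percentage points, one standard deviation
- a reading of substrate is of its free form alone

1. the target in the flask at 15 h, as a percentage of the substrate charged
2. the over-reaction product in the flask at 15 h, as a percentage of the substrate charged
3. concentration of reagent at 15 h, in M

In the autumn run, 32.4% of the substrate is unaccounted for at 40.0 min and 32.2% at 90.0 min. This reads as a reversibly bound form of substrate and reagent, with binding constant K = bound/([substrate][reagent]). Two bookkeepings give K at both times, and a constant must not move.

If target keeps the reagent, K runs from 88.1 M⁻¹ to 3180 M⁻¹, a drift of 1.56 powers of ten. If target releases it, K runs from 43.7 M⁻¹ to 57.2 M⁻¹, a drift of 0.117, which is smaller. So the first bookkeeping is dropped, and K is taken as 50.0 M⁻¹.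

The autumn target slope from 50.0 min to 90.0 min, over the mean free substrate, reads 0.319 h⁻¹. Taking target to come from free substrate, the unconverted pool of free and bound substrate decays pseudo-first-order at that constant divided by a slowing factor, which in the flask, with [reagent] taken at its charge, is 4.00: S = 1 + K[reagent], the pool over its free part.

This reckoning leaves 30.3% of the pool in the flask at 15 h, so target plus over-reaction product come to 69.7%. The bound part of that pool holds reagent, leaving [reagent] in the flask at 0.0487 M. Over-reaction product in the autumn run reads 0.3% at the last time against a scatter of 0.5 percentage points, so no split between the two products is reckoned.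

The forecast differs: target 87% (72% to 97%), over-reaction product 12% (2% to 26%), and reagent 0.0042 M (0.0012 M to 0.0092 M), reasoned “with reagent held in the adduct”.

The flask gives target 66.1%, over-reaction product 5.34% and reagent 0.0479 M, so the two products total 71.4% against the 69.7% reckoned.

    substrate → target (k = 0.320 h⁻¹)
    target → over-reaction product (k = 0.00760 h⁻¹)
    substrate + reagent ⇌ intermediate A (K = 47.0 M⁻¹, k = 56.0 M⁻¹ h⁻¹)
    intermediate C ⇌ intermediate D (K = 0.400, k = 0.0970 h⁻¹)
    substrate + reagent → intermediate B (k = 1.50 M⁻¹ h⁻¹)
    intermediate B → intermediate C (k = 0.0890 h⁻¹)

The neighbouring flask charged with 0.24 M of reagent has S = 13.0, 3.25 times the 4.00 of the first flask, which leaves 69.2% of the pool at 15 h and gives 30.8% for the two products together. That flask gives target 28.3% and over-reaction product 2.00%, together 30.3%.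

(The numbers in the tables are calculated for substances that don't exist, noise included.)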